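The slope of the logarithm of target against time stayed put while partner moved, and that slope was what I handed over. The flasks, readings and questions stood as follows.

| setting | dusk | spring | summer | Friday's | Tuesday's | Thursday's | Wednesday's |
|---|---|---|---|---|---|---|---|
| starting material | 0.50 M | 0.50 M | 0.50 M | 0.50 M | 0.50 M | 0.50 M | 0.50 M |
| partner | 1.25 M | 0.84 M | 1.9 M | 1.25 M | 1.25 M | 1.25 M | 1.25 M |
| second substrate | 0.50 M | 0.50 M | 0.50 M | 0.500 M | 0.500 M | 0.500 M (fed, over 2.40 min) | 0.500 M |
| free catalyst | 0.50 mM | 0.50 mM | 0.50 mM | 0.50 mM | 0.50 mM | 0.50 mM | 0.50 mM |
| remark | run made earlier | run made earlier | run made earlier | everything together in a closed stirred flask, run for 3.0 min | one stirred flow tank at steady state, fed with the mixture as stated, mean residence time 3.0 min | a stirred flask in which second substrate is dosed at a steady rate over 2.40 min without added volume, worked up at 3.0 min | plug flow through a tube for 3.0 min, no back-mixing |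
| time |  |  |  | 3.0 min |  | 3.0 min | 3.0 min |

| run | time / min | target / % |
|---|---|---|
| dusk | 0.667 | 80.3 |
| dusk | 1.33 | 65.4 |
| dusk | 2.00 | 54.2 |
| dusk | 2.50 | 46.3 |
| dusk | 3.00 | 38.7 |
| spring | 0.500 | 68.6 |
| spring | 1.00 | 61.6 |
| spring | 1.33 | 56.2 |
| spring | 2.00 | 46.4 |
| spring | 2.50 | 39.3 |
| summer | 0.200 | 90.8 |
| summer | 0.667 | 81.3 |
| summer | 1.00 | 73.1 |
| summer | 1.50 | 61.9 |
| summer | 2.50 | 44.8 |

(each reading ± 0.5 percentage points)

* the set-up with the highest amount of target at the outlet or at the end, in percent of the starting material put in ("none" if the first two lie within 2 percentage points) (Friday's / Tuesday's / Thursday's / Wednesday's / none)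
* amount of target at the outlet or at the end, in percent of the starting material put in, Friday's
* amount of target at the outlet or at the end, in percent of the starting material put in, Tuesday's
* amount of target at the outlet or at the end, in percent of the starting material put in, Thursday's
* amount of target at the outlet or at the end, in percent of the starting material put in, Wednesday's

- the stated concentrations are those of everything mixed, before any reaction; amounts are the same in each set-up
- the feed brings no volume worth counting
- the earlier runs were made in a closed, stirred flask

From 1.33 min on, the dusk run fell with a slope of 0.314 min⁻¹, which I called the fading rate, the fraction of target lost per minute at each moment. The spring run read 0.300 min⁻¹ and the summer run 0.326 min⁻¹, close to each other, though summer held twice the partner of spring.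

So I reckoned by the age of the target. After 3.0 min in the closed flask or the tube, the fading left 39.0% of the charge as target. What I wanted left alone was the clock, since target was still fading at the last readings. No run varied second substrate, so Thursday's was my weakest figure, and in this reckoning of my own, which is not the forecast's, I gave dosing no credit and put Thursday's near that number too. Tuesday's tank mixes ages and keeps one part in one plus rate times residence time, 51.5% of what it makes, more than the closed flask. Unconverted starting material lowers that somewhat, yet I named Tuesday's best.

The forecast, which parted from my own reckoning on Thursday's and on the best set-up, gave 38.7% for Friday's, 47% for Tuesday's, 50% for Thursday's and 38.7% for Wednesday's, and named Thursday's, on the ground that “Dosing keeps second substrate low early and gives a lag”.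

The flasks gave 39.2% on Friday's, 39.2% on Wednesday's, 38.6% on Thursday's and 45.3% on Tuesday's, so Tuesday's led. Thursday's ended with 61.3% of isomer of the product, level with Friday's 60.7%. Tuesday's tank let out 11.2% of starting material unconverted, and the fading rate on the remainder gives 45.7% of target.

    starting material + partner + free catalyst → free catalyst + target (k = 500 M⁻² s⁻¹)
    second substrate + partner + free catalyst → free catalyst + second product (k = 430 M⁻² s⁻¹)
    free catalyst + target → spent catalyst (k = 0.0140 M⁻¹ s⁻¹)
    partner → decomposed reagent (k = 0.00190 s⁻¹)
    target ⇌ isomer of the product (K = 20.0, k = 0.00560 s⁻¹)

A closed flask like Friday's with 1.2 M of second substrate ended with partner, the limiting reagent there, at 0% and with 23% of starting material unconverted. The fading rate on the remainder gives 30.0%, and the computed flask gave 29.6%.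

All runs were generated by integration with constants of no real substance; noise was put on by code.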